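A direct plan would build ring A last: the trianion of the geranylated 3,5-diketo ester A1 would be acylated by the (S)-silyloxy Weinreb amide A2, whose stereocentre would come from transfer hydrogenation of a β-keto amide; the triketo ester A3 would be desilylated, closed to the ring C dihydropyranone and aromatised by heat through the acylketene A4.
Weakest would be the polyanion acylation of A1 by A2 (several acidic sites; the tetracarbonyl product can cyclise or lose silanol), the one-flask desilylation, cyclodehydration and thermolysis (aromatisation without precedent; 110 °C risks pyranones and racemisation at C2), and the two silylations, which add length only to mask a carbinol.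

**Strategy.** The route would rest on the C2–C1' bond: ring B would be joined last, as an arylboronic acid, to the C2=C3–C4=O enone of an achiral 6-geranylchromone that already holds rings A and C. One rhodium-catalysed asymmetric 1,4-addition would couple the two halves and set C2, the only stereocentre, under ligand control. No polycarbonyl chain, polyanion or thermal aromatisation would then be needed, and the carbinol protection would disappear. Ring A would be bought as 5,7-dihydroxychromone; its chelated 5-OH would direct iodination to C6, which fixes the position of the geranyl group before a Stille coupling.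

Key step: step 8

Assumption: the rhodium catalyst is taken to discriminate the faces of the chromone as it does those of cyclohex-2-enone, so the (S)-bisphosphine is assigned; were the sense opposite, the (R)-ligand would be used with no other change.

**Route**

Step 1
Reactants: 1 5,7-dihydroxy-4H-chromen-4-one; 2 chloromethyl methyl ether
Product: 3 5-hydroxy-7-(methoxymethoxy)-4H-chromen-4-one
Conditions: MOMCl (1.1 eq), iPr2NEt (1.5 eq), CH2Cl2, 0 °C → rt
Reagents that add atoms: chloromethyl methyl ether (2), COCCl
Why: Williamson-type O-alkylation should take only the 7-OH, the more acidic vinylogous-acid phenol, because the 5-OH is held in a hydrogen bond to the C4 carbonyl.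

Step 2
Reactants: 3 5-hydroxy-7-(methoxymethoxy)-4H-chromen-4-one; 4 benzyltrimethylammonium dichloroiodate
Product: 5 5-hydroxy-6-iodo-7-(methoxymethoxy)-4H-chromen-4-one
Conditions: BnNMe3ICl2 (1.1 eq), CaCO3 (1.5 eq), CH2Cl2/MeOH (5:2), rt, dark
Reagents that add atoms: benzyltrimethylammonium dichloroiodate (4), C[N+](C)(C)Cc1ccccc1.Cl[I-]Cl
Why: Electrophilic aromatic iodination with the mild ICl2 salt should go ortho to the free chelated 5-OH at C6 and not at C8, the outcome known for 5-hydroxy-7-alkoxy flavones, while CaCO3 takes up HCl so that the acetal survives.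

Step 3
Reactants: 5 5-hydroxy-6-iodo-7-(methoxymethoxy)-4H-chromen-4-one; 2 chloromethyl methyl ether
Product: 6 6-iodo-5,7-bis(methoxymethoxy)-4H-chromen-4-one
Conditions: NaH (1.3 eq), DMF, 0 °C; then MOMCl (1.5 eq), 0 °C → rt
Reagents that add atoms: chloromethyl methyl ether (2), COCCl
Why: Williamson etherification of the sodium phenoxide masks the hindered, chelating 5-OH, which would otherwise bind rhodium like an acetylacetonate ligand in the key step.

Step 4
Reactants: 7 geranyl chloride; 8 tributyltin hydride
Product: 10 tributyl[(2E)-3,7-dimethylocta-2,6-dien-1-yl]stannane, via tributylstannyllithium 9 (not isolated)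
Conditions: Bu3SnH, LiN(iPr)2 (1.05 eq), THF, 0 °C; then 7, −78 → 0 °C
Reagents that add atoms: tributyltin hydride (8), CCCC[SnH](CCCC)CCCC; geranyl chloride (7), ClC/C=C(\C)CCC=C(C)C
Why: SN2 displacement of the primary allylic chloride by the stannyl anion, made by deprotonation of the tin hydride, should give the linear stannane with the E-alkene unchanged.

Step 5
Reactants: 6 6-iodo-5,7-bis(methoxymethoxy)-4H-chromen-4-one; 10 tributyl[(2E)-3,7-dimethylocta-2,6-dien-1-yl]stannane
Product: 11 6-[(2E)-3,7-dimethylocta-2,6-dien-1-yl]-5,7-bis(methoxymethoxy)-4H-chromen-4-one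
Conditions: Pd(PPh3)4 (10 mol %), 10 (1.5 eq), DMF (degassed), 95 °C
Reagents that add atoms: tributyl[(2E)-3,7-dimethylocta-2,6-dien-1-yl]stannane (10), CCCC[Sn](CCCC)(CCCC)C/C=C(\C)CCC=C(C)C
Why: Migita–Kosugi–Stille coupling, in which zerovalent palladium inserts into the C6–I bond and reductive elimination at the unhindered CH2 end of the allyl ligand should give the linear E-geranyl arene, as known for prenyl stannanes with 6-iodo flavones.

Step 6
Reactants: 12 4-bromo-2,6-dimethoxyphenol; 2 chloromethyl methyl ether
Product: 13 5-bromo-1,3-dimethoxy-2-(methoxymethoxy)benzene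
Conditions: MOMCl (1.3 eq), iPr2NEt (2 eq), CH2Cl2, 0 °C → rt
Reagents that add atoms: chloromethyl methyl ether (2), COCCl
Why: Williamson-type MOM protection allows the aryllithium to be formed and keeps the later flavanone free of a 4'-OH, which would open a quinone methide path to racemisation.

Step 7
Reactants: 13 5-bromo-1,3-dimethoxy-2-(methoxymethoxy)benzene; 14 triisopropyl borate
Product: 17 [3,5-dimethoxy-4-(methoxymethoxy)phenyl]boronic acid, via aryllithium 15 (not isolated), via lithium aryltriisopropoxyborate 16 (not isolated)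
Conditions: n-BuLi (1.1 eq), THF, −78 °C; B(OiPr)3 (1.5 eq), −78 °C → rt; cold 1 M HCl to pH 6
Reagents that add atoms: triisopropyl borate (14), CC(C)OB(OC(C)C)OC(C)C; water, O
Why: Bromine–lithium exchange and borylation of the aryllithium with a trialkyl borate, followed by hydrolysis of the borate ester at pH 6, which should leave the MOM ether intact.

Step 8
Reactants: 11 6-[(2E)-3,7-dimethylocta-2,6-dien-1-yl]-5,7-bis(methoxymethoxy)-4H-chromen-4-one; 17 [3,5-dimethoxy-4-(methoxymethoxy)phenyl]boronic acid
Product: 18 (2S)-6-[(2E)-3,7-dimethylocta-2,6-dien-1-yl]-2-[3,5-dimethoxy-4-(methoxymethoxy)phenyl]-5,7-bis(methoxymethoxy)-2,3-dihydro-4H-chromen-4-one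
Conditions: [Rh(OH)(cod)]2 (2.5 mol %), (S)-(6,6'-dimethoxybiphenyl-2,2'-diyl)bis[bis(3,4,5-trifluorophenyl)phosphane] (5.5 mol %), 17 (2.0 eq), toluene/H2O (10:1), 35 °C, no added base
Reagents that add atoms: [3,5-dimethoxy-4-(methoxymethoxy)phenyl]boronic acid (17), COCOc1c(OC)cc(B(O)O)cc1OC
Why: Hayashi–Miyaura asymmetric 1,4-addition: the boronic acid transmetalates to the hydroxo complex of monovalent rhodium, the aryl–rhodium species inserts the C2=C3 bond of the chromone with the aryl group going to C2, and water protonates the oxa-π-allyl rhodium enolate, returning Rh–OH. The closest known reaction is the rhodium/chiral bisphosphine (or chiral diene) addition of arylboronic acids to chromones to give 2-arylchroman-4-ones. No ring is closed; the step forms the C2–C1' bond between the finished A/C bicycle and ring B. C2 is set by the ligand alone, the (S)-bisphosphine being expected to expose the Re face of C2 (O1 > C3 > H), the same spatial face as in the cyclohex-2-enone to (S)-3-arylcyclohexanone case, which corresponds to (2S). The step needs chemoselectivity for the enone over the two trisubstituted alkenes, which do not insert into aryl–rhodium bonds, and protonation of the enolate faster than β-aryloxide elimination (opening of ring C), which the base-free water-containing medium, the low temperature and the electron-poor ligand should secure.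

Step 9
Reactants: 18 (2S)-6-[(2E)-3,7-dimethylocta-2,6-dien-1-yl]-2-[3,5-dimethoxy-4-(methoxymethoxy)phenyl]-5,7-bis(methoxymethoxy)-2,3-dihydro-4H-chromen-4-one
Product: 19 (2S)-6-[(2E)-3,7-dimethylocta-2,6-dien-1-yl]-5,7-dihydroxy-2-(4-hydroxy-3,5-dimethoxyphenyl)-2,3-dihydro-4H-chromen-4-one (target CNP0372687.1)
Conditions: 3 M aq. HCl/MeOH (1:5), 45 °C, 1–2 h; NaHCO3 work-up
Reagents that add atoms: none
Why: Acid-catalysed acetal exchange with methanol removes the three MOM groups, and brief exposure at moderate temperature should spare the geranyl alkenes and C2, since flavanones open and racemise through the chalcone mainly under basic conditions.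

**Compound list**

1 | 5,7-dihydroxy-4H-chromen-4-one | O=c1ccoc2cc(O)cc(O)c12 | starting material
2 | chloromethyl methyl ether | COCCl | starting material
3 | 5-hydroxy-7-(methoxymethoxy)-4H-chromen-4-one | O=c1ccoc2cc(OCOC)cc(O)c12 | intermediate
4 | benzyltrimethylammonium dichloroiodate | C[N+](C)(C)Cc1ccccc1.Cl[I-]Cl | starting material
5 | 5-hydroxy-6-iodo-7-(methoxymethoxy)-4H-chromen-4-one | O=c1ccoc2cc(OCOC)c(I)c(O)c12 | intermediate
6 | 6-iodo-5,7-bis(methoxymethoxy)-4H-chromen-4-one | O=c1ccoc2cc(OCOC)c(I)c(OCOC)c12 | intermediate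
7 | geranyl chloride, (2E)-1-chloro-3,7-dimethylocta-2,6-diene | ClC/C=C(\C)CCC=C(C)C | starting material
8 | tributyltin hydride | CCCC[SnH](CCCC)CCCC | starting material
9 | tributylstannyllithium | [Li][Sn](CCCC)(CCCC)CCCC | intermediate (not isolated)
10 | tributyl[(2E)-3,7-dimethylocta-2,6-dien-1-yl]stannane | CCCC[Sn](CCCC)(CCCC)C/C=C(\C)CCC=C(C)C | intermediate
11 | 6-[(2E)-3,7-dimethylocta-2,6-dien-1-yl]-5,7-bis(methoxymethoxy)-4H-chromen-4-one | O=c1ccoc2cc(OCOC)c(C/C=C(\C)CCC=C(C)C)c(OCOC)c12 | intermediate
12 | 4-bromo-2,6-dimethoxyphenol | COc1cc(Br)cc(OC)c1O | starting material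
13 | 5-bromo-1,3-dimethoxy-2-(methoxymethoxy)benzene | COCOc1c(OC)cc(Br)cc1OC | intermediate
14 | triisopropyl borate | CC(C)OB(OC(C)C)OC(C)C | starting material
15 | [3,5-dimethoxy-4-(methoxymethoxy)phenyl]lithium | [Li]c1cc(OC)c(OCOC)c(OC)c1 | intermediate (not isolated)
16 | lithium [3,5-dimethoxy-4-(methoxymethoxy)phenyl]triisopropoxyborate | [Li+].CC(C)O[B-](OC(C)C)(OC(C)C)c1cc(OC)c(OCOC)c(OC)c1 | intermediate (not isolated)
17 | [3,5-dimethoxy-4-(methoxymethoxy)phenyl]boronic acid | COCOc1c(OC)cc(B(O)O)cc1OC | intermediate
18 | (2S)-6-[(2E)-3,7-dimethylocta-2,6-dien-1-yl]-2-[3,5-dimethoxy-4-(methoxymethoxy)phenyl]-5,7-bis(methoxymethoxy)-2,3-dihydro-4H-chromen-4-one | COCOc1c(OC)cc([C@@H]2CC(=O)c3c(cc(OCOC)c(C/C=C(\C)CCC=C(C)C)c3OCOC)O2)cc1OC | intermediate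
19 | (2S)-6-[(2E)-3,7-dimethylocta-2,6-dien-1-yl]-5,7-dihydroxy-2-(4-hydroxy-3,5-dimethoxyphenyl)-2,3-dihydro-4H-chromen-4-one | COc1cc([C@@H]2CC(=O)c3c(cc(O)c(C/C=C(\C)CCC=C(C)C)c3O)O2)cc(OC)c1O | target

**Count and risks**

Total step count: 9. Longest linear sequence: 6 steps (steps 1, 2, 3, 5, 8 and 9).

Steps most likely to fail:

1. Step 8 (key step). Carbometalation of the electron-rich, peri-substituted chromone may be slow. The rhodium enolate may expel the aryloxide and open ring C, with non-selective re-closure. The electron-rich boronic acid may protodeboronate. Facial selectivity may fall below that seen on simpler chromones. The fallback would give up catalyst-controlled addition in favour of resolution. It would set out from 11 and 17: the ligand-free, more active diene complex [Rh(OH)(cod)]2 (dioxane/H2O, 50 °C) would give the racemic flavanone F1. Kinetic resolution by Noyori asymmetric transfer hydrogenation (RuCl(p-cymene)[(R,R)-TsDPEN], HCO2H/Et3N 5:2, EtOAc, rt, stopped just past half conversion) should reduce the (2R)-enantiomer to the cis-(2R,4R)-flavan-4-ol F2, by analogy with acetophenone and with hydride entering trans to the aryl group. The unreacted (2S)-ketone would be separated by chromatography, and the route would be rejoined at 18.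

2. Step 5. The allyl group may transpose during transmetalation, giving the branched linalyl-type isomer. The alkene geometry may erode through σ–π–σ interconversion of the allylpalladium intermediate. Oxidative addition into the doubly ortho-substituted C–I bond may be slow, with loss of iodine by protonolysis. The fallback would reverse the polarity of the partners. Setting out from 6, Miyaura borylation (B2pin2, PdCl2(dppf), KOAc, dioxane, 85 °C) would give the pinacol boronate F3. Suzuki–Miyaura allyl–aryl coupling with geranyl chloride 7 (Pd(PPh3)4, CsF, dioxane, 70 °C) would follow, in which the E-configured π-allyl complex formed by oxidative addition should be arylated at its CH2 terminus. It would come back to the route at 11.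

3. Step 9. Protic acid may cyclise the geranyl chain onto the freed 5- or 7-OH (chroman formation) or hydrate its alkenes, and reversible opening of ring C may erode the enantiomeric purity. The fallback would change the order of events so that the geranyl group never meets acid. Setting out from 6, the rhodium addition of 17 under the conditions of step 8 would give the iodo flavanone F4. HCl/MeOH would remove the three MOM groups to give the iodo triol F5. Neutral Stille coupling of F5 with stannane 10 (Pd(PPh3)4, DMF, 90 °C) would install the geranyl group last, arriving at 19.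

**Further compounds**

F1 | step 8 | racemic 6-[(2E)-3,7-dimethylocta-2,6-dien-1-yl]-2-[3,5-dimethoxy-4-(methoxymethoxy)phenyl]-5,7-bis(methoxymethoxy)-2,3-dihydro-4H-chromen-4-one | COCOc1c(OC)cc(C2CC(=O)c3c(cc(OCOC)c(C/C=C(\C)CCC=C(C)C)c3OCOC)O2)cc1OC
F2 | step 8 | (2R,4R)-6-[(2E)-3,7-dimethylocta-2,6-dien-1-yl]-2-[3,5-dimethoxy-4-(methoxymethoxy)phenyl]-5,7-bis(methoxymethoxy)-3,4-dihydro-2H-chromen-4-ol | COCOc1c(OC)cc([C@H]2C[C@@H](O)c3c(cc(OCOC)c(C/C=C(\C)CCC=C(C)C)c3OCOC)O2)cc1OC
F3 | step 5 | 5,7-bis(methoxymethoxy)-6-(4,4,5,5-tetramethyl-1,3,2-dioxaborolan-2-yl)-4H-chromen-4-one | O=c1ccoc2cc(OCOC)c(B3OC(C)(C)C(C)(C)O3)c(OCOC)c12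
F4 | step 9 | (2S)-6-iodo-2-[3,5-dimethoxy-4-(methoxymethoxy)phenyl]-5,7-bis(methoxymethoxy)-2,3-dihydro-4H-chromen-4-one | COCOc1c(OC)cc([C@@H]2CC(=O)c3c(cc(OCOC)c(I)c3OCOC)O2)cc1OC
F5 | step 9 | (2S)-5,7-dihydroxy-2-(4-hydroxy-3,5-dimethoxyphenyl)-6-iodo-2,3-dihydro-4H-chromen-4-one | COc1cc([C@@H]2CC(=O)c3c(cc(O)c(I)c3O)O2)cc(OC)c1O
A1 | direct plan | tert-butyl 2-geranyl-3,5-dioxohexanoate | CC(=O)CC(=O)C(C/C=C(\C)CCC=C(C)C)C(=O)OC(C)(C)C
A2 | direct plan | (3S)-3-(tert-butyldimethylsilyloxy)-3-[4-(tert-butyldimethylsilyloxy)-3,5-dimethoxyphenyl]-N-methoxy-N-methylpropanamide | CON(C)C(=O)C[C@H](O[Si](C)(C)C(C)(C)C)c1cc(OC)c(O[Si](C)(C)C(C)(C)C)c(OC)c1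
A3 | direct plan | tert-butyl (9S)-9-(tert-butyldimethylsilyloxy)-9-[4-(tert-butyldimethylsilyloxy)-3,5-dimethoxyphenyl]-2-geranyl-3,5,7-trioxononanoate | CC(C)(C)OC(=O)C(C/C=C(\C)CCC=C(C)C)C(=O)CC(=O)CC(=O)C[C@H](O[Si](C)(C)C(C)(C)C)c1cc(OC)c(O[Si](C)(C)C(C)(C)C)c(OC)c1
A4 | direct plan | 2-geranyl-4-[(2S)-2-(4-hydroxy-3,5-dimethoxyphenyl)-4-oxo-3,4-dihydro-2H-pyran-6-yl]-3-oxobut-1-en-1-one (acylketene) | O=C=C(C/C=C(\C)CCC=C(C)C)C(=O)CC1=CC(=O)C[C@@H](c2cc(OC)c(O)c(OC)c2)O1
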